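**Strategy.** Everything rests on disconnecting ring C of the 2,3-cis flavanone unit (the one carrying the 4-hydroxyphenyl group) into a phloroglucinol-derived aryloxide and a trans-β-lactone that hangs on C3 of the finished trans flavanone unit. The key step exploits that O1–C2–C3–C4 of this ring is a β-aryloxy acid in disguise: the aryloxide opens the strained lactone at its benzylic carbon with inversion (bond O1–C2, which fixes C2 cis to C3), and the freed carboxyl is then acylated onto the ortho carbon of the same arene (bond C4–C4a) in the same flask. The lactone stems from an auxiliary-controlled anti-aldol on a flavanone-3-acetic acid.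

Key step: step 8

Remark: unprimed locants refer to the cis unit (4-hydroxyphenyl) and double-primed locants to the trans unit (4-methoxyphenyl); compounds 7 and 9 are racemic and are drawn as their (2S,3R) enantiomers; compounds 1, 2, 5, 8, 11 and 18 are taken as commercial.

**Step 1**
Reactants: 1 phloroglucinol; 2 succinic anhydride
Product: 3 4-oxo-4-(2,4,6-trihydroxyphenyl)butanoic acid
Conditions: AlCl3, PhNO2, 25 → 60 °C; then ice, 2 M HCl
Reagents that add atoms: none
Why: Friedel–Crafts acylation of the symmetrical, strongly activated triol by the opened anhydride should stop at the mono-ketone because the acyl group deactivates the ring, and it installs the whole chain C4''–C3''–C3–C4 at once; no stereocentre is formed.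

**Step 2**
Reactants: 3 4-oxo-4-(2,4,6-trihydroxyphenyl)butanoic acid
Product: 4 benzyl 4-[2,4-bis(benzyloxy)-6-hydroxyphenyl]-4-oxobutanoate
Conditions: BnBr (3 equiv), K2CO3, DMF, 0 → 23 °C
Reagents that add atoms: benzyl bromide, BrCc1ccccc1
Why: Williamson-type O-alkylation should take the carboxylate and the two more acidic phenols, while the phenol hydrogen-bonded to the aryl ketone stays free, as is usual for acylphloroglucinols; no stereocentre is formed.

**Step 3**
Reactants: 4 benzyl 4-[2,4-bis(benzyloxy)-6-hydroxyphenyl]-4-oxobutanoate; 5 4-methoxybenzaldehyde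
Product: 7 rac-trans-2-[5,7-bis(benzyloxy)-2-(4-methoxyphenyl)-4-oxochroman-3-yl]acetic acid, via chalcone acid 6 (not isolated)
Conditions: KOH (aq), EtOH, 23 °C; then AcOH to pH 5, NaOAc, EtOH, reflux
Reagents that add atoms: potassium hydroxide, [K+].[OH-]
Why: Claisen–Schmidt condensation at the only enolisable ketone α-CH2 with concurrent ester saponification gives the α-substituted 2'-hydroxychalcone, whose 6-endo-trig oxa-Michael closure is reversible, so C2'' and C3'' should settle as the thermodynamic trans (diequatorial) racemate.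

**Step 4**
Reactants: 7 rac-trans-2-[5,7-bis(benzyloxy)-2-(4-methoxyphenyl)-4-oxochroman-3-yl]acetic acid; 8 (R)-4-benzyl-2-oxazolidinone
Product: 10 (R)-4-benzyl-3-{2-[(2S,3R)-5,7-bis(benzyloxy)-2-(4-methoxyphenyl)-4-oxochroman-3-yl]acetyl}oxazolidin-2-one, via mixed pivalic anhydride 9 (not isolated)
Conditions: t-BuCOCl, Et3N, THF, −20 °C; then 8, LiCl, 23 °C; chromatographic separation of the diastereomers
Reagents that add atoms: none
Why: N-acylation through the mixed pivalic anhydride under LiCl/Et3N is non-enolising and converts the racemic acid into two covalent diastereomers, so the (2S,3R) imide 10 should be obtainable by chromatography from its (2R,3S)-configured diastereomer, which fixes the absolute configuration of the trans unit by separation.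

**Step 5**
Reactants: 10 (R)-4-benzyl-3-{2-[(2S,3R)-5,7-bis(benzyloxy)-2-(4-methoxyphenyl)-4-oxochroman-3-yl]acetyl}oxazolidin-2-one; 11 4-(benzyloxy)benzaldehyde
Product: 13 (R)-4-benzyl-3-{(2S,3R)-3-[4-(benzyloxy)phenyl]-2-[(2S,3R)-5,7-bis(benzyloxy)-2-(4-methoxyphenyl)-4-oxochroman-3-yl]-3-hydroxypropanoyl}oxazolidin-2-one, via TMS ether 12 (not isolated)
Conditions: MgCl2 (20 mol%), Et3N, Me3SiCl, EtOAc, 23 °C; then aq. citric acid, MeOH, 0 °C
Reagents that add atoms: none
Why: In this Evans anti-aldol reaction, soft enolisation of the chelating imide (not of the hindered, monodentate ring ketone) should give the chelated (Z)-magnesium enolate, which adds to the aldehyde on the face away from the auxiliary benzyl group through a boat-type transition state with silyl trapping of the aldolate, setting C3 (S) and the carbinol carbon (R) anti under auxiliary control.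

**Step 6**
Reactants: 13 (R)-4-benzyl-3-{(2S,3R)-3-[4-(benzyloxy)phenyl]-2-[(2S,3R)-5,7-bis(benzyloxy)-2-(4-methoxyphenyl)-4-oxochroman-3-yl]-3-hydroxypropanoyl}oxazolidin-2-one
Product: 15 (2S,3R)-3-[4-(benzyloxy)phenyl]-2-[(2S,3R)-5,7-bis(benzyloxy)-2-(4-methoxyphenyl)-4-oxochroman-3-yl]-3-hydroxypropanoic acid, via peroxy acid 14 (not isolated)
Conditions: LiOH, H2O2, THF–H2O, 0 °C; then aq. Na2SO3; then 1 M HCl to pH 3, 0 °C
Reagents that add atoms: hydrogen peroxide (as lithium hydroperoxide), OO
Why: Hydroperoxide cleavage of the N-acyloxazolidinone attacks the exocyclic carbonyl selectively, and the cold, weakly basic medium should neither epimerise the α-carbon, nor open the flavanone, nor induce retro-aldol; no stereocentre is touched.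

**Step 7**
Reactants: 15 (2S,3R)-3-[4-(benzyloxy)phenyl]-2-[(2S,3R)-5,7-bis(benzyloxy)-2-(4-methoxyphenyl)-4-oxochroman-3-yl]-3-hydroxypropanoic acid
Product: 17 (3S,4R)-4-[4-(benzyloxy)phenyl]-3-[(2S,3R)-5,7-bis(benzyloxy)-2-(4-methoxyphenyl)-4-oxochroman-3-yl]oxetan-2-one, via mixed sulfonic anhydride 16 (not isolated)
Conditions: PhSO2Cl, pyridine, 0 → 4 °C; cold work-up, used crude
Reagents that add atoms: none
Why: Carboxyl-activation β-lactonisation (4-exo-trig attack of the hydroxyl on the sulfonic–carboxylic mixed anhydride) proceeds with retention at the carbinol carbon, so the anti acid should give the trans lactone, which is kept cold and free of Lewis acid because an electron-rich 4-aryl β-lactone can ionise or decarboxylate.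

**Step 8**
Reactants: 17 (3S,4R)-4-[4-(benzyloxy)phenyl]-3-[(2S,3R)-5,7-bis(benzyloxy)-2-(4-methoxyphenyl)-4-oxochroman-3-yl]oxetan-2-one; 18 3,5-bis(benzyloxy)phenol
Product: 21 (2S,3S)-5,7-bis(benzyloxy)-2-[4-(benzyloxy)phenyl]-3-[(2S,3R)-5,7-bis(benzyloxy)-2-(4-methoxyphenyl)-4-oxochroman-3-yl]chroman-4-one, via potassium carboxylate 19 (not isolated), via mixed trifluoroacetic anhydride 20 (not isolated)
Conditions: KOt-Bu, 18-crown-6, THF, 0 → 23 °C; then solvent switch to CH2Cl2, (CF3CO)2O, 0 °C
Reagents that add atoms: none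
Why: Proposed new method: the potassium aryloxide of 18 should attack the benzylic C4 of the strained trans-β-lactone in an SN2 alkyl–oxygen cleavage (attack at the acyl carbon is reversible because the aryl ester alkoxide re-closes to the lactone, whereas carboxylate formation is not), forming O1–C2 with inversion, after which the anhydride reagent converts carboxylate 19 into mixed anhydride 20, which acylates the ortho carbon of the same 3,5-dibenzyloxyphenoxy ring to form C4–C4a. The closest known chemistry is the opening of β-propiolactone and β-butyrolactone by phenoxides at the alkyl carbon to give 3-aryloxy acids and the acid-mediated cyclisation of 3-aryloxypropanoic acids to chroman-4-ones; their one-flask merger on a 3,4-disubstituted 4-aryl lactone is the part without precedent. Ring C of the second flavanone is closed by a 6-exo-trig intramolecular Friedel–Crafts acylation, and since both ortho positions of the aryloxy ring are equivalent only the 5,7-dioxygenated regioisomer can form. C2 is set by stereospecific inversion of the lactone carbinol carbon (R to S) and C3 is carried over unchanged, so the trans lactone must give the 2,3-cis flavanone, and no base is present once the C4 ketone exists, which protects this kinetically fragile cis arrangement. The step needs SN2 opening to outrun ionisation, decarboxylation and C3 deprotonation, which low temperature, a crown-ether-activated aryloxide in an aprotic medium and the absence of Lewis acid should secure, while the hindered tertiary C3''–H and the thermodynamic trans geometry of the first flavanone make that unit tolerant of the aryloxide.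

**Step 9**
Reactants: 21 (2S,3S)-5,7-bis(benzyloxy)-2-[4-(benzyloxy)phenyl]-3-[(2S,3R)-5,7-bis(benzyloxy)-2-(4-methoxyphenyl)-4-oxochroman-3-yl]chroman-4-one
Product: 22 (2S,3S)-5,7-dihydroxy-2-(4-hydroxyphenyl)-3-[(2S,3R)-5,7-dihydroxy-2-(4-methoxyphenyl)-4-oxochroman-3-yl]chroman-4-one
Conditions: H2 (1 atm), Pd/C (10% Pd), EtOAc–MeOH, 23 °C
Reagents that add atoms: none
Why: Catalytic hydrogenolysis of the five aryl benzyl ethers is neutral, so the methyl ether, both ketones, the two ring C2–O bonds and the epimerisable cis C2/C3 pair should be left untouched; no stereocentre is formed.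

**Compound list**
1 | phloroglucinol (benzene-1,3,5-triol) | Oc1cc(O)cc(O)c1 | starting material
2 | succinic anhydride | O=C1CCC(=O)O1 | starting material
3 | 4-oxo-4-(2,4,6-trihydroxyphenyl)butanoic acid | OC(=O)CCC(=O)c1c(O)cc(O)cc1O | intermediate
4 | benzyl 4-[2,4-bis(benzyloxy)-6-hydroxyphenyl]-4-oxobutanoate | O=C(CCC(=O)c1c(O)cc(OCc2ccccc2)cc1OCc1ccccc1)OCc1ccccc1 | intermediate
5 | 4-methoxybenzaldehyde | COc1ccc(C=O)cc1 | starting material
6 | (E)-3-[2,4-bis(benzyloxy)-6-hydroxybenzoyl]-4-(4-methoxyphenyl)but-3-enoic acid (chalcone acid) | COc1ccc(/C=C(\CC(=O)O)C(=O)c2c(O)cc(OCc3ccccc3)cc2OCc2ccccc2)cc1 | intermediate (not isolated)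
7 | rac-trans-2-[5,7-bis(benzyloxy)-2-(4-methoxyphenyl)-4-oxochroman-3-yl]acetic acid (racemate, drawn as 2S,3R) | COc1ccc([C@H]2Oc3cc(OCc4ccccc4)cc(OCc4ccccc4)c3C(=O)[C@@H]2CC(=O)O)cc1 | intermediate
8 | (R)-4-benzyl-2-oxazolidinone | O=C1N[C@H](Cc2ccccc2)CO1 | starting material
9 | mixed pivalic anhydride of 7 (racemate, drawn as 2S,3R) | COc1ccc([C@H]2Oc3cc(OCc4ccccc4)cc(OCc4ccccc4)c3C(=O)[C@@H]2CC(=O)OC(=O)C(C)(C)C)cc1 | intermediate (not isolated)
10 | (R)-4-benzyl-3-{2-[(2S,3R)-5,7-bis(benzyloxy)-2-(4-methoxyphenyl)-4-oxochroman-3-yl]acetyl}oxazolidin-2-one | COc1ccc([C@H]2Oc3cc(OCc4ccccc4)cc(OCc4ccccc4)c3C(=O)[C@@H]2CC(=O)N2[C@H](Cc3ccccc3)COC2=O)cc1 | intermediate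
11 | 4-(benzyloxy)benzaldehyde | O=Cc1ccc(OCc2ccccc2)cc1 | starting material
12 | O-trimethylsilyl ether of 13 | COc1ccc([C@H]2Oc3cc(OCc4ccccc4)cc(OCc4ccccc4)c3C(=O)[C@@H]2[C@H](C(=O)N2[C@H](Cc3ccccc3)COC2=O)[C@@H](O[Si](C)(C)C)c2ccc(OCc3ccccc3)cc2)cc1 | intermediate (not isolated)
13 | (R)-4-benzyl-3-{(2S,3R)-3-[4-(benzyloxy)phenyl]-2-[(2S,3R)-5,7-bis(benzyloxy)-2-(4-methoxyphenyl)-4-oxochroman-3-yl]-3-hydroxypropanoyl}oxazolidin-2-one | COc1ccc([C@H]2Oc3cc(OCc4ccccc4)cc(OCc4ccccc4)c3C(=O)[C@@H]2[C@H](C(=O)N2[C@H](Cc3ccccc3)COC2=O)[C@@H](O)c2ccc(OCc3ccccc3)cc2)cc1 | intermediate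
14 | peroxy acid corresponding to 15 | COc1ccc([C@H]2Oc3cc(OCc4ccccc4)cc(OCc4ccccc4)c3C(=O)[C@@H]2[C@H](C(=O)OO)[C@@H](O)c2ccc(OCc3ccccc3)cc2)cc1 | intermediate (not isolated)
15 | (2S,3R)-3-[4-(benzyloxy)phenyl]-2-[(2S,3R)-5,7-bis(benzyloxy)-2-(4-methoxyphenyl)-4-oxochroman-3-yl]-3-hydroxypropanoic acid | COc1ccc([C@H]2Oc3cc(OCc4ccccc4)cc(OCc4ccccc4)c3C(=O)[C@@H]2[C@H](C(=O)O)[C@@H](O)c2ccc(OCc3ccccc3)cc2)cc1 | intermediate
16 | benzenesulfonic–carboxylic mixed anhydride of 15 | COc1ccc([C@H]2Oc3cc(OCc4ccccc4)cc(OCc4ccccc4)c3C(=O)[C@@H]2[C@H](C(=O)OS(=O)(=O)c2ccccc2)[C@@H](O)c2ccc(OCc3ccccc3)cc2)cc1 | intermediate (not isolated)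
17 | (3S,4R)-4-[4-(benzyloxy)phenyl]-3-[(2S,3R)-5,7-bis(benzyloxy)-2-(4-methoxyphenyl)-4-oxochroman-3-yl]oxetan-2-one (trans-β-lactone) | COc1ccc([C@H]2Oc3cc(OCc4ccccc4)cc(OCc4ccccc4)c3C(=O)[C@@H]2[C@@H]2C(=O)O[C@H]2c2ccc(OCc3ccccc3)cc2)cc1 | intermediate
18 | 3,5-bis(benzyloxy)phenol | Oc1cc(OCc2ccccc2)cc(OCc2ccccc2)c1 | starting material
19 | potassium (2S,3S)-3-[3,5-bis(benzyloxy)phenoxy]-3-[4-(benzyloxy)phenyl]-2-[(2S,3R)-5,7-bis(benzyloxy)-2-(4-methoxyphenyl)-4-oxochroman-3-yl]propanoate | COc1ccc([C@H]2Oc3cc(OCc4ccccc4)cc(OCc4ccccc4)c3C(=O)[C@@H]2[C@H](C(=O)[O-])[C@H](Oc2cc(OCc3ccccc3)cc(OCc3ccccc3)c2)c2ccc(OCc3ccccc3)cc2)cc1.[K+] | intermediate (not isolated)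
20 | mixed trifluoroacetic anhydride of the acid of 19 | COc1ccc([C@H]2Oc3cc(OCc4ccccc4)cc(OCc4ccccc4)c3C(=O)[C@@H]2[C@H](C(=O)OC(=O)C(F)(F)F)[C@H](Oc2cc(OCc3ccccc3)cc(OCc3ccccc3)c2)c2ccc(OCc3ccccc3)cc2)cc1 | intermediate (not isolated)
21 | (2S,3S)-5,7-bis(benzyloxy)-2-[4-(benzyloxy)phenyl]-3-[(2S,3R)-5,7-bis(benzyloxy)-2-(4-methoxyphenyl)-4-oxochroman-3-yl]chroman-4-one | COc1ccc([C@H]2Oc3cc(OCc4ccccc4)cc(OCc4ccccc4)c3C(=O)[C@@H]2[C@@H]2C(=O)c3c(OCc4ccccc4)cc(OCc4ccccc4)cc3O[C@@H]2c2ccc(OCc3ccccc3)cc2)cc1 | intermediate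
22 | (2S,3S)-5,7-dihydroxy-2-(4-hydroxyphenyl)-3-[(2S,3R)-5,7-dihydroxy-2-(4-methoxyphenyl)-4-oxochroman-3-yl]chroman-4-one | COc1ccc([C@H]2Oc3cc(O)cc(O)c3C(=O)[C@@H]2[C@@H]2C(=O)c3c(O)cc(O)cc3O[C@@H]2c2ccc(O)cc2)cc1 | target

**Step count.** Total: 9 steps. Longest linear sequence: 9 steps (1 and 2 to 22).

**Steps most likely to fail**

1. Step 8 (the proposed new method). The benzylic lactone carbon may ionise instead of undergoing clean SN2 attack, which would erode the inversion. The lactone may decarboxylate to the styrene-type alkene. The aryloxide may deprotonate C3 and open the lactone to the acrylate. It may also open the first flavanone by retro-oxa-Michael reaction. The fallback sets out from 15 and comes back at 21, building the same two bonds by known reactions in separate operations. Acid 15 would be esterified (Me3SiCHN2, MeOH–toluene, 0 °C) to the methyl ester F1. A Mitsunobu etherification with 18 (PPh3, DIAD, toluene, 0 °C) should give the aryl ether ester F2 with inversion at the carbinol carbon. Neutral ester cleavage (Me3SnOH, 1,2-dichloroethane, 70 °C) would give the free acid F3. Intramolecular Friedel–Crafts acylation ((CF3CO)2O, CH2Cl2, 0 °C) would then close ring C to 21.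

2. Step 5. Enolisation of the β-branched imide may be slow, the ring ketone may be enolised or silylated competitively, and facial control may be weak if the resident C3'' stereocentre opposes the auxiliary. The fallback sets out from 10 and comes back at 17, replacing auxiliary control by a substrate-controlled thiol ester enolate aldol–lactonisation that also bypasses steps 6 and 7. Imide 10 would be cleaved (LiOH, H2O2, THF–H2O, 0 °C) to the enantiopure acid F4. This would be converted (PhSH, DCC, DMAP, CH2Cl2) into the S-phenyl thioester F5. Kinetic deprotonation of the unhindered thioester CH2 (LiN(SiMe3)2, THF, −78 °C), addition of 11 and warming to 0 °C should let the lithium aldolate expel thiophenolate and close directly to the trans lactone 17. Facial selectivity would then rest on C3'', and the diastereomers would be separated.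

3. Step 4. The two diastereomeric imides may co-elute or co-crystallise, and the flavanone stereocentres may partly re-equilibrate by reversible ring opening during separation. The fallback sets out from 7 and comes back at 10, resolving before the auxiliary is attached. Racemic 7 would be crystallised with one enantiomer of 1-phenylethylamine (chosen by screening) to give the less soluble ammonium salt F6. Acidification (1 M HCl, EtOAc) would free the enantiopure acid F4. The step 4 acylation (t-BuCOCl, Et3N; then 8, LiCl) would then give 10 as a single diastereomer without chromatography of diastereomers.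

**Further compounds**
F1 | step 8 | methyl (2S,3R)-3-[4-(benzyloxy)phenyl]-2-[(2S,3R)-5,7-bis(benzyloxy)-2-(4-methoxyphenyl)-4-oxochroman-3-yl]-3-hydroxypropanoate | COc1ccc([C@H]2Oc3cc(OCc4ccccc4)cc(OCc4ccccc4)c3C(=O)[C@@H]2[C@H](C(=O)OC)[C@@H](O)c2ccc(OCc3ccccc3)cc2)cc1
F2 | step 8 | methyl (2S,3S)-3-[3,5-bis(benzyloxy)phenoxy]-3-[4-(benzyloxy)phenyl]-2-[(2S,3R)-5,7-bis(benzyloxy)-2-(4-methoxyphenyl)-4-oxochroman-3-yl]propanoate | COc1ccc([C@H]2Oc3cc(OCc4ccccc4)cc(OCc4ccccc4)c3C(=O)[C@@H]2[C@H](C(=O)OC)[C@H](Oc2cc(OCc3ccccc3)cc(OCc3ccccc3)c2)c2ccc(OCc3ccccc3)cc2)cc1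
F3 | step 8 | (2S,3S)-3-[3,5-bis(benzyloxy)phenoxy]-3-[4-(benzyloxy)phenyl]-2-[(2S,3R)-5,7-bis(benzyloxy)-2-(4-methoxyphenyl)-4-oxochroman-3-yl]propanoic acid | COc1ccc([C@H]2Oc3cc(OCc4ccccc4)cc(OCc4ccccc4)c3C(=O)[C@@H]2[C@H](C(=O)O)[C@H](Oc2cc(OCc3ccccc3)cc(OCc3ccccc3)c2)c2ccc(OCc3ccccc3)cc2)cc1
F4 | step 5 | 2-[(2S,3R)-5,7-bis(benzyloxy)-2-(4-methoxyphenyl)-4-oxochroman-3-yl]acetic acid (single enantiomer of 7) | COc1ccc([C@H]2Oc3cc(OCc4ccccc4)cc(OCc4ccccc4)c3C(=O)[C@@H]2CC(=O)O)cc1
F5 | step 5 | S-phenyl 2-[(2S,3R)-5,7-bis(benzyloxy)-2-(4-methoxyphenyl)-4-oxochroman-3-yl]ethanethioate | COc1ccc([C@H]2Oc3cc(OCc4ccccc4)cc(OCc4ccccc4)c3C(=O)[C@@H]2CC(=O)Sc2ccccc2)cc1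
F6 | step 4 | 1-phenylethylammonium 2-[(2S,3R)-5,7-bis(benzyloxy)-2-(4-methoxyphenyl)-4-oxochroman-3-yl]acetate (amine stereochemistry not shown) | COc1ccc([C@H]2Oc3cc(OCc4ccccc4)cc(OCc4ccccc4)c3C(=O)[C@@H]2CC(=O)[O-])cc1.CC([NH3+])c1ccccc1
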